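The numbers are made up.

Target forms when an open intermediate meets a second intermediate, so I follow one substrate unit through two forks, and at each fork in a tank it may leave instead of going on.

| setting | grey | teal | amber | blue |
|---|---|---|---|---|
| substrate | 0.058 M | 0.058 M (fed, over 40.0 s) | 0.058 M | 0.058 M |
| partner | 0.0870 M | 0.0870 M | 0.0870 M | 0.0870 M |
| remark | one stirred flow tank at steady state, fed with the mixture as stated, mean residence time 50 s | a stirred flask in which substrate is dosed at a steady rate over 40.0 s without added volume, worked up at 50 s | everything together in a closed stirred flask, run for 50 s | a single well-mixed tank run continuously and read at steady state, 150 s in it on average |
| time |  | 50 s | 50 s |  |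

    substrate → open intermediate (k1 = 0.023 s⁻¹)
    partner → second intermediate (k2 = 0.017 s⁻¹)
    open intermediate + second intermediate → target (k3 = 0.28 M⁻¹ s⁻¹)
    substrate + target ⇌ idle adduct, settled at all times (K4 = 65 M⁻¹)

- percent here means substrate units held: one idle adduct counts as two
- what is said of target includes idle adduct
- the stated concentrations are those of everything mixed, before any reaction; amounts are the same in each set-up
- the feed brings no volume worth counting
- in an amount of target, one idle adduct counts as one target
- run time (teal): 50 s

- the set-up with the highest amount of target at the outlet or at the end, in percent of the substrate put in ("none" if the first two lie within 2 percentage points) (grey / teal / amber / blue / none)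
- amount of target at the outlet or at the end, in percent of the substrate put in, grey
- amount of target at the outlet or at the end, in percent of the substrate put in, teal
- amount of target at the outlet or at the end, in percent of the substrate put in, amber
- amount of target at the outlet or at the end, in percent of the substrate put in, blue

I climb the time scales from the fastest. The idle adduct is kept at balance at every moment, and the equilibrium constant times starting [substrate] in amber is 3.8, so target facing that charge stands at that many idle adducts to one free target, and idle adduct still counts as target. Next comes opening, with a mean wait of 43.5 s for substrate and 58.8 s for partner. In a tank, a molecule with mean wait t and residence time τ goes on with chance τ/(τ+t). If I hold [second intermediate] at the opened share of the partner charge, coupling becomes pseudo-first-order, with a wait of its own. The lines give both tanks: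

grey: substrate opens 0.535, partner opens 0.459, coupling wait 89.3 s, product 19.2%

blue: substrate opens 0.775, partner opens 0.718, coupling wait 57.1 s, product 56.1%

That product, the chance that one substrate unit opens and then couples before leaving, is my two-fork chance. In grey the coupling wait is the longest rung of the ladder. Each target removes a second intermediate and each idle adduct holds a substrate unit, so I expect the tanks to fall below these marks. My reckoning gives no figure for the flasks. Teal's substrate enters on average at 20.0 s and stays 30.0 s, less than amber's 50 s, so I place teal below amber, and I place blue first.

The forecast gives grey 14.8%, teal 8.3%, amber 15% and blue 40.2%, and names blue: “Blue is best, mainly because of its longer residence time.” Its blue figure stands lower than my mark, and like me it puts blue first and teal lower than amber.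

The simulation names blue, with grey 14.8%, teal 8.31%, amber 15.1% and blue 40.2%. At blue's outlet, 18.7% of the substrate charged is still substrate. Grey reaches 0.771 of its two-fork chance and blue 0.717 of its own. The flow tank at 500 s, ten times grey's residence time, has a two-fork chance of 84.3%, and it gives 67.0%, which is 0.795 of that chance.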